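The readings are calculated for substances that don't exist; noise was put on by code.

At 8.00 h, the last reading of the autumn run, the left-handed substrate stood at 38.7% and the right-handed substrate at 48.0%. I wanted to get from such a pair what had not been read: the excess in the product.

| setting | summer | dawn | autumn | flask |
|---|---|---|---|---|
| left-handed substrate | 0.14 M | 0.22 M | 0.10 M | 0.10 M |
| right-handed substrate | 0.14 M | 0.22 M | 0.10 M | 0.10 M |
| partner | 4 equiv (fed, over 5.0 h) | 4 equiv (fed, over 5.0 h) | 4 equiv (fed, over 5.0 h) | 4.00 equiv (fed, over 5.0 h) |
| racemization catalyst | 10 mol% | 10 mol% | 10 mol% | 10 mol% |
| impurity | 1.3 mM | 1.3 mM | 2.6 mM | 1.3 mM |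
| remark | run made earlier; the fed solution adds 0.20 times the starting volume | run made earlier; the fed solution adds 0.20 times the starting volume | run made earlier; the fed solution adds 0.20 times the starting volume | the fed solution adds 0.20 times the starting volume |
| time |  |  |  | 6.0 h |

- summer (time / h: left-handed substrate / %, right-handed substrate / %): 1.00: 49.0, 50.4; 2.00: 47.2, 49.4; 3.00: 45.8, 49.1; 4.00: 43.5, 47.6; 5.00: 41.4, 47.1; 6.00: 38.0, 47.6; 8.00: 36.1, 47.0
- dawn (time / h: left-handed substrate / %, right-handed substrate / %): 0.417: 50.5, 50.5; 1.00: 49.1, 50.3; 2.00: 47.2, 49.7; 3.00: 44.4, 48.4; 4.00: 41.2, 47.7; 6.00: 36.0, 46.8; 8.00: 32.7, 45.7
- autumn (time / h: left-handed substrate / %, right-handed substrate / %): 0.500: 50.0, 50.0; 1.00: 49.7, 50.0; 2.00: 48.0, 49.8; 4.00: 44.4, 49.4; 8.00: 38.7, 48.0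

(each reading ± 0.3 percentage points)

- partner is single-handed; left-handed substrate and right-handed substrate are mirror images of each other, charged as a racemate, each of them at the stated concentration
- charges are per starting volume, the dose included; the dosed solution carries all of it
- what was read earlier has a scatter of 0.3 percentage points, one standard deviation
- steps that have been proposed: racemization catalyst + impurity -> spent catalyst A; left-handed substrate + racemization catalyst <-> right-handed substrate + racemization catalyst; partner + right-handed substrate -> right-handed product; partner + left-handed substrate -> left-handed product; partner + racemization catalyst -> spent catalyst B; 2 partner -> homo dimer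
- an excess is the difference of the two amounts in percent of their sum
- an excess is below zero if the other one leads
- the handed part of partner does not stay in what it makes, so the products of the two hands are mirror images too

* part of the left-handed substrate and right-handed substrate charged together that has reacted at 6.0 h
* excess of left-handed product over right-handed product in the product at 6.0 h
* excess of right-handed substrate over left-handed substrate among what is left of the two at 6.0 h

I built the flask up one process at a time. With the two main steps alone, partner taking each hand of substrate, each unit of product removes one unit of its own hand. The gap (right-handed minus left-handed substrate, as fractions of the charge) then equals left-handed minus right-handed product, and the part reacted, c, equals their sum. So the gap over c, which I called the gap share, was the product excess itself. In the autumn run: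

gap share = gap / c = 69.9%

Then I added racemization. Each turn moves one unit from right to left and leaves c alone, but it narrows the gap by two units. With T the amount moved:

product excess = gap share + 2 T / c

So the gap share became a floor under the excess while the right hand leads. The remaining steps, which take partner or catalyst, act on neither hand directly. So the line stands.

The new flask has the autumn charge with 1.3 mM of impurity against 2.6 mM, so I expected a similar gap share and an excess above it. That floor is a reading and carries the scatter.

The forecast gave 10.4% reacted, a product excess of 79% and a substrate excess of 8.5%, on the view that “Racemization is slow and the partner is largely wasted”. Its excess stood above my floor, with T at 0.3 points.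

The flask gave 10.7% reacted, a product excess of 92.8% and a substrate excess of 8.06%.

    racemization catalyst + impurity → spent catalyst A (k = 49.0 /M/min)
    left-handed substrate + racemization catalyst ⇌ right-handed substrate + racemization catalyst, rate k2*[racemization catalyst]*[left-handed substrate] forward; the back reaction follows from the equilibrium constant (k = 0.388 /M/min)
    partner + right-handed substrate → right-handed product (k = 1.45 × 10⁻⁴ /M/min)
    partner + left-handed substrate → left-handed product (k = 0.00422 /M/min)
    partner + racemization catalyst → spent catalyst B (k = 0.0275 /M/min)
    2 partner → homo dimer (k = 0.00711 /M/min)

The flask's gap share was 67.5%, near the autumn 69.9%, and its excess stood 25 percentage points above that. So T was 1.35% of the charge, more than the right-handed product of 0.383%. With 10.0 equiv of partner, the neighbour flask had a gap share of 77.3% under its excess of 92.1%, so its T was 1.44%. Read at 60.0 h instead of 6.00 h, the flask had 30.1% reacted against 10.7%, so the early hour of the reading held c down, as the largest single effect but not the main reason, for those 19 points close 22% of what was missing.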